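## The problem

Compound 18 is (1R,3R,5R)-4,4-dimethyl-1,3-bis(3-methylbut-2-en-1-yl)-5-(2-methylpropanoyl)-6-oxabicyclo[3.2.1]octane-7,8-dione. Working labels used throughout: C1 (prenylated bridgehead), C2 (lactone carbonyl), O3, C4 (oxygenated bridgehead carrying the isobutyryl group), C5 (gem-dimethyl carbon), C6 (prenyl-bearing methine), C7 (methylene), C8 (bridging ketone).

- A cyclohexanone (C1, C7, C6, C5, C4, C8) is spanned 1,3 by the lactone bridge C2–O3. Both bridgeheads are quaternary, and C4, with four different non-hydrogen substituents, sits next to the quaternary C5. The C4–C5 bond is the hardest bond in the molecule.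
- There are three stereocentres. The bridge allows only one relative arrangement of C1 and C4, so C4 can dictate C1.
- C6 is independent. Its prenyl group lies on the face away from the lactone bridge (equatorial on the chair), and this position can be reached by equilibration only while C6 carries a carbonyl substituent.
- The two trisubstituted alkenes will not survive strong acid, electrophilic oxidants such as SeO2, or free radicals. The non-enolisable β-dicarbonyl arrays around C1 and C4, with the electron-poor C8 ketone, invite retro-Claisen cleavage by hydroxide or alkoxide.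
- The enabling feature: the five-membered ring (C1, C2, O3, C4, C8) is a tetronic acid alkylated at its nucleophilic carbon C1, and only the methylene C7 separates C1 from C6. An acceptor C6=C7 hung from C4 through C5 is all that is needed to close the carbocycle.

## Retrosynthesis

**18 to 15.** The C6 prenyl group is cut at its C=C bond (isopropylidene Wittig) to the acetaldehyde 17, and 17 is cut one carbon back through enol ether 16 to the C6 carbaldehyde 15. A prenyl group cannot activate C6=C7 for ring closure; a formyl group on C6 does, and it also makes C6 epimerisable. The price is three steps after the ring closure. The forward steps need ylides that take an aldehyde in the presence of two hindered ketones and a lactone.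

**15 to 14.** The bond C1–C7 is cut. It is the only ring bond whose formation joins a stabilised carbon nucleophile to an unhindered primary carbon. Cutting C4–C5, C5–C6 or C4–C8 instead would ask a late cation, radical or acyl anion to build or approach a quaternary centre. Precursor 14 is a monocyclic 3-prenyl tetronic acid with one stereocentre (C4) and a 2-substituted acrolein attached through C5. The forward Michael addition must go through carbon, and C6 must settle in its equatorial configuration.

**14 to 12.** The enal is traced back through the allylic alcohol 13 to its silyl ether 12. An enal would not survive the amide bases used to build the tetronic acid and would cyclise prematurely, so it is unmasked only at the end.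

**12 to 7 and 9.** The bond C1–C8 is cut (Lacey–Dieckmann condensation), then the ester bond O3–C2, giving ester 11 and from it the tertiary alcohol 7 and acid chloride 9, made from acid 8. The acid brings the C1 prenyl group in intact. The forward reactions must acylate a very hindered tertiary hydroxyl and must prefer Claisen attack on the ester to aldol attack on the isobutyryl ketone.

**7 to 5.** The allylic C–O bond is removed, through diol 6, to the isopropenyl compound 5. An isopropenyl group is the simplest carrier of the future acrolein, and its single allylic methyl leaves no choice of site. The oxidation must come before any prenyl group is present.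

**5 to 3 and 4.** The bond C4–C5 is cut by a retro-ene step to the vicinal tricarbonyl compound 3 and the symmetrical alkene 4. Alkylation of a C4 enolate with a tertiary electrophile is not possible. A sigmatropic route (O–H insertion of 2 into an allylic alcohol, then [2,3]-Wittig shift) cuts the same bond but offers no secure control of the carbanion face; it is kept as a reserve. The ene reaction forms both adjacent quaternary carbons and the isopropenyl group in one step and places the only reagent-controlled stereocentre, C4, under a chiral copper bisoxazoline catalyst.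

**3 to 1.** The central carbonyl of 3 is traced through diazo ester 2 to the commercial keto ester 1 (diazo transfer, then oxygen transfer).

## Roads not taken

**Alternative 1:** cut C4–C8 and the lactone bond O3–C2.
- Forward step: a triazolium-derived carbene with Cs2CO3 turns the C8 aldehyde of the open-chain keto aldehyde A1 into an acyl anion equivalent that adds to the C4 carbonyl of its 1,2-diketone. This gives the cyclic ketol A2, which would lactonise to 18.
- Merits: the ring, the bridging ketone and the C4 carbinol are made in one catalytic step; both prenyl groups are in place; no homologation follows; the lactone closes intramolecularly instead of by intermolecular acylation of a hindered alcohol. In these respects it is better than the chosen plan.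
- Weak points: the aldehyde sits on the quaternary C1, where Breslow intermediates form slowly. The electrophile is a ketone next to the quaternary C5, with the second ketone competing. A1 carries a base-labile α-formyl ester. C1 and C6 must both be set in an open chain with no mutual control, and the new C4 hydroxyl must come out cis to the ester.
- Comparison: the chosen plan sets only C4 by catalyst and relays the other two stereocentres through the bridge and through equilibration.

**Alternative 2:** cut C4–C5 late.
- Forward step: triflic acid protonates the isopropenyl group of the enolised furandione A3, and the tertiary cation at C5 is captured by enol carbon C4 to give the bis-allyl bicycle A4. Double cross-metathesis with an isobutylene donor and the second-generation Grubbs catalyst would finish 18.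
- Merits: the hardest bond is made intramolecularly and the endgame is one step, shorter than the three steps of the chosen plan.
- Weak points: C4 is the enol carbon of a tricarbonyl system and a poor nucleophile. The enol and carbonyl oxygens should capture the cation first. Proton loss toward C6 or a hydride shift from C6 would erase that stereocentre. A3 needs C1 and C6 set independently, and its non-enolisable furandione is easily opened by nucleophiles.
- Comparison: the chosen plan forms C4–C5 at the start, intermolecularly and under catalyst control, where failure costs little, and closes the ring at an unhindered carbon.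

**Alternative 3:** cut C5–C6.
- Forward step: Fe(acac)3 and PhSiH3 transfer a hydrogen atom to the isopropenyl group of the bis-enal A5, and the tertiary C5 radical adds 6-exo to C6 of the enal arm on its own face, giving A6.
- Merits: radical conjugate addition is well suited to bonds at quaternary carbon. Because C1 is prochiral, the single stereocentre C4 decides C1 and the precursor is built by a simple double alkylation. In stereochemical economy before ring closure it is at least as good as the chosen plan.
- Weak points: C6 is set kinetically and, bearing a CH2CHO group, cannot be corrected. The C5 radical sits next to a carbon with two acyl groups, so a 1,2-acyl shift can compete. Two enals are exposed to the hydride source. The spare arm of A6 must be cut back by two carbons before both ends are olefinated.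
- Comparison: the chosen plan sets against this a polar ring closure and a C6 centre that corrects itself.

Key step: step 11

Assumption (step 3): the ligand antipode taken is the one that exposes the Si face of the chelated central ketone, giving (R)-5.
Assumption (step 12): enol ether 16 forms as an E/Z mixture, and both isomers hydrolyse to 17.

## Route

Step 1
Reactants: 1 methyl 4-methyl-3-oxopentanoate
Product: 2 methyl 2-diazo-4-methyl-3-oxopentanoate
Conditions: 4-acetamidobenzenesulfonyl azide, Et3N, MeCN, 0 °C to rt
Reagents that add atoms: 4-acetamidobenzenesulfonyl azide, CC(=O)Nc1ccc(cc1)S(=O)(=O)N=[N+]=[N-]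
Why: Regitz diazo transfer to the doubly activated methylene of a β-keto ester; the sulfonamide by-product is removed by filtration.

Step 2
Reactants: 2 methyl 2-diazo-4-methyl-3-oxopentanoate
Product: 3 methyl 4-methyl-2,3-dioxopentanoate
Conditions: dimethyldioxirane, acetone, 0 °C to rt; then 4 Å molecular sieves
Reagents that add atoms: dimethyldioxirane, CC1(C)OO1
Why: Oxygen-atom transfer from the dioxirane to the diazo carbon with loss of N2 is the standard route from 2-diazo-3-keto esters to vicinal tricarbonyl compounds and leaves only acetone. The central carbonyl hydrates readily, so 3 is dried before use.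

Step 3
Reactants: 3 methyl 4-methyl-2,3-dioxopentanoate; 4 2,3-dimethylbut-2-ene
Product: 5 methyl (2R)-2-hydroxy-3,3,4-trimethyl-2-(2-methylpropanoyl)pent-4-enoate
Conditions: Cu(SbF6)2 with tBu-box [2,2'-(propane-2,2-diyl)bis(4-tert-butyl-4,5-dihydrooxazole)] (10 mol%, antipode chosen to give (R)-5), 4 Å molecular sieves, CH2Cl2, 0 °C to rt
Reagents that add atoms: none
Why: Enantioselective carbonyl-ene reaction of a 2,3-diketo ester under a divalent copper bisoxazoline catalyst: the central ketone, the most electrophilic carbonyl, is chelated together with the ester carbonyl, and the symmetrical alkene offers twelve equivalent allylic hydrogens, so there is no regiochemical issue. The tert-butyl groups shield one face of the chelated ketone, and attack on the open Si face sets C4 as (R); C4–C5 and the isopropenyl group arise together.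

Step 4
Reactants: 5 methyl (2R)-2-hydroxy-3,3,4-trimethyl-2-(2-methylpropanoyl)pent-4-enoate
Product: 6 methyl (2R)-2-hydroxy-4-(hydroxymethyl)-3,3-dimethyl-2-(2-methylpropanoyl)pent-4-enoate
Conditions: SeO2 (0.5 equiv), tBuOOH, CH2Cl2, rt
Reagents that add atoms: selenium dioxide (catalytic oxygen carrier), O=[Se]=O; tert-butyl hydroperoxide, CC(C)(C)OO
Why: Allylic oxidation with catalytic SeO2 (ene reaction, then [2,3]-sigmatropic shift) at the only allylic C–H position, the vinylic methyl; the C5 methyls are not allylic. It is placed before any prenyl group is present, because trisubstituted alkenes react faster.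

Step 5
Reactants: 6 methyl (2R)-2-hydroxy-4-(hydroxymethyl)-3,3-dimethyl-2-(2-methylpropanoyl)pent-4-enoate
Product: 7 methyl (2R)-4-{[(tert-butyldimethylsilyl)oxy]methyl}-2-hydroxy-3,3-dimethyl-2-(2-methylpropanoyl)pent-4-enoate
Conditions: TBSCl, imidazole, CH2Cl2, 0 °C
Reagents that add atoms: tert-butyldimethylsilyl chloride, CC(C)(C)[Si](C)(C)Cl
Why: Silylation of the primary allylic alcohol; the tertiary hydroxyl at C4, flanked by a quaternary carbon and two carbonyl groups, does not react.

Step 6
Reactants: 8 5-methylhex-4-enoic acid
Product: 9 5-methylhex-4-enoyl chloride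
Conditions: (COCl)2, DMF (cat.), CH2Cl2, 0 °C to rt; evaporate
Reagents that add atoms: oxalyl chloride, ClC(=O)C(Cl)=O
Why: Acid chloride formation through the chloroiminium species from DMF, run cold so that the HCl formed does not add to the trisubstituted alkene; 9 is used crude.

Step 7
Reactants: 7 methyl (2R)-4-{[(tert-butyldimethylsilyl)oxy]methyl}-2-hydroxy-3,3-dimethyl-2-(2-methylpropanoyl)pent-4-enoate; 9 5-methylhex-4-enoyl chloride
Product: 11 methyl (2R)-4-{[(tert-butyldimethylsilyl)oxy]methyl}-3,3-dimethyl-2-[(5-methylhex-4-enoyl)oxy]-2-(2-methylpropanoyl)pent-4-enoate, via lithium alkoxide 10 (not isolated)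
Conditions: LiN(SiMe3)2 (1.05 equiv), THF, −78 °C; then 9 (1.5 equiv), −78 to 0 °C
Reagents that add atoms: none
Why: O-acylation of a lithium alkoxide by an acid chloride (addition–elimination); the neutral hydroxyl is too shielded and too electron-poor to be acylated under amine catalysis. Keeping amine bases out also avoids dehydrohalogenation of 9 to a ketene that could undergo intramolecular [2+2] cycloaddition with its own alkene.

Step 8
Reactants: 11 methyl (2R)-4-{[(tert-butyldimethylsilyl)oxy]methyl}-3,3-dimethyl-2-[(5-methylhex-4-enoyl)oxy]-2-(2-methylpropanoyl)pent-4-enoate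
Product: 12 (5S)-5-(3-{[(tert-butyldimethylsilyl)oxy]methyl}-2-methylbut-3-en-2-yl)-4-hydroxy-3-(3-methylbut-2-en-1-yl)-5-(2-methylpropanoyl)furan-2(5H)-one
Conditions: LiN(SiMe3)2 (2.5 equiv), THF, −78 to 0 °C; then cold 1 M HCl
Reagents that add atoms: none
Why: Lacey–Dieckmann condensation: the ester enolate attacks the adjacent methyl ester in a 5-exo-trig closure, and deprotonation of the tetronic acid formed makes the step irreversible. Aldol addition to the isobutyryl ketone is reversible and should drain into the tetronate; C4 is quaternary and cannot epimerise.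

Step 9
Reactants: 12 (5S)-5-(3-{[(tert-butyldimethylsilyl)oxy]methyl}-2-methylbut-3-en-2-yl)-4-hydroxy-3-(3-methylbut-2-en-1-yl)-5-(2-methylpropanoyl)furan-2(5H)-one
Product: 13 (5S)-4-hydroxy-5-[3-(hydroxymethyl)-2-methylbut-3-en-2-yl]-3-(3-methylbut-2-en-1-yl)-5-(2-methylpropanoyl)furan-2(5H)-one
Conditions: HF·pyridine, pyridine, THF, 0 °C to rt
Reagents that add atoms: none
Why: Buffered fluoride cleavage of the primary silyl ether; the medium is too weakly acidic to protonate the prenyl alkene, and the tetronic acid is inert to it.

Step 10
Reactants: 13 (5S)-4-hydroxy-5-[3-(hydroxymethyl)-2-methylbut-3-en-2-yl]-3-(3-methylbut-2-en-1-yl)-5-(2-methylpropanoyl)furan-2(5H)-one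
Product: 14 (5S)-5-(3-formyl-2-methylbut-3-en-2-yl)-4-hydroxy-3-(3-methylbut-2-en-1-yl)-5-(2-methylpropanoyl)furan-2(5H)-one
Conditions: MnO2 (activated, excess), CH2Cl2, rt
Reagents that add atoms: none
Why: MnO2 oxidises allylic alcohols selectively under neutral, non-nucleophilic conditions. No amine is present, so the enal can be filtered off and cyclised deliberately in the next step.

Step 11
Reactants: 14 (5S)-5-(3-formyl-2-methylbut-3-en-2-yl)-4-hydroxy-3-(3-methylbut-2-en-1-yl)-5-(2-methylpropanoyl)furan-2(5H)-one
Product: 15 (1R,3R,5R)-4,4-dimethyl-1-(3-methylbut-2-en-1-yl)-5-(2-methylpropanoyl)-7,8-dioxo-6-oxabicyclo[3.2.1]octane-3-carbaldehyde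
Conditions: pyrrolidine (20 mol%), CH2Cl2, rt
Reagents that add atoms: none
Why: Pyrrolidine and the tetronic acid (about as acidic as a carboxylic acid) form an ammonium tetronate, the amine condenses reversibly with the aldehyde to an iminium ion, and the tetronate carbon C1 adds to the terminal methylene C7; the enamine formed is protonated at C6 and hydrolysed, returning the catalyst. The closest known reaction type is the amine-catalysed intramolecular Michael addition of cyclic 1,3-dicarbonyl compounds to enals, the first stage of α,α'-annulations that give bicyclo[3.2.1]octanones. One ring is closed, the six-membered carbocycle (C1, C8, C4, C5, C6, C7), in a 6-(enolendo)-endo-trig mode in which C7 reaches C1 perpendicular to the tetronate plane. C1 is controlled by C4: the acrolein arm hangs from C4 on one face of the planar tetronate and can bond only to that face, the one-atom C8 bridge excluding the other diastereomer. C6 is set under thermodynamic control: its proton exchanges through the enamine, and the formyl group settles equatorial on the chair, away from the lactone bridge, where it avoids the 1,3-diaxial contact with C2 and O3. The step needs carbon rather than oxygen attack; addition through the C8 enol oxygen gives a β-tetronyloxy aldehyde that reverts by E1cB elimination under the same conditions, whereas the C-adduct has lost its acidic enol and, with only catalytic amine present, is the neutral resting point. The prenyl alkene and the hindered isobutyryl ketone are spectators.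

Step 12
Reactants: 15 (1R,3R,5R)-4,4-dimethyl-1-(3-methylbut-2-en-1-yl)-5-(2-methylpropanoyl)-7,8-dioxo-6-oxabicyclo[3.2.1]octane-3-carbaldehyde
Product: 16 (1R,3S,5R)-3-(2-methoxyethenyl)-4,4-dimethyl-1-(3-methylbut-2-en-1-yl)-5-(2-methylpropanoyl)-6-oxabicyclo[3.2.1]octane-7,8-dione (E/Z mixture)
Conditions: Ph3P(CH2OMe)Cl, KN(SiMe3)2, THF, 0 °C; then 15, −78 to 0 °C
Reagents that add atoms: (methoxymethyl)triphenylphosphonium chloride, COC[P+](c1ccccc1)(c1ccccc1)c1ccccc1.[Cl-]
Why: Wittig reaction of the non-stabilised methoxymethylidene ylide, which at low temperature takes the aldehyde in preference to the two ketones (both flanked by quaternary carbons) and the lactone. A slight deficiency of base leaves no free amide, and any epimerisation at C6 only restores the thermodynamic epimer.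

Step 13
Reactants: 16 (1R,3S,5R)-3-(2-methoxyethenyl)-4,4-dimethyl-1-(3-methylbut-2-en-1-yl)-5-(2-methylpropanoyl)-6-oxabicyclo[3.2.1]octane-7,8-dione
Product: 17 [(1R,3S,5R)-4,4-dimethyl-1-(3-methylbut-2-en-1-yl)-5-(2-methylpropanoyl)-7,8-dioxo-6-oxabicyclo[3.2.1]octan-3-yl]acetaldehyde
Conditions: 2 M HCl (aq), THF, 0 °C to rt
Reagents that add atoms: water, O
Why: Acid hydrolysis of the enol ether (protonation at carbon, hydration, loss of methanol) is far faster than protonation of the prenyl alkene. C6 now carries a CH2 group and can no longer epimerise.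

Step 14
Reactants: 17 [(1R,3S,5R)-4,4-dimethyl-1-(3-methylbut-2-en-1-yl)-5-(2-methylpropanoyl)-7,8-dioxo-6-oxabicyclo[3.2.1]octan-3-yl]acetaldehyde
Product: 18 (1R,3R,5R)-4,4-dimethyl-1,3-bis(3-methylbut-2-en-1-yl)-5-(2-methylpropanoyl)-6-oxabicyclo[3.2.1]octane-7,8-dione
Conditions: iPrPPh3I, n-BuLi, THF, 0 °C; then 17, −78 to 0 °C
Reagents that add atoms: isopropyltriphenylphosphonium iodide, CC(C)[P+](c1ccccc1)(c1ccccc1)c1ccccc1.[I-]
Why: Wittig olefination with the isopropylidene ylide completes the second prenyl group; the aldehyde reacts at −78 °C while the hindered ketones do not. The ylide is made with a slight deficiency of n-butyllithium so that no alkyllithium reaches the carbonyl groups.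

## Compound list

1 | methyl 4-methyl-3-oxopentanoate | CC(C)C(=O)CC(=O)OC | starting material
2 | methyl 2-diazo-4-methyl-3-oxopentanoate | CC(C)C(=O)C(=[N+]=[N-])C(=O)OC | intermediate
3 | methyl 4-methyl-2,3-dioxopentanoate | CC(C)C(=O)C(=O)C(=O)OC | intermediate
4 | 2,3-dimethylbut-2-ene | CC(C)=C(C)C | starting material
5 | methyl (2R)-2-hydroxy-3,3,4-trimethyl-2-(2-methylpropanoyl)pent-4-enoate | CC(C)C(=O)[C@@](O)(C(=O)OC)C(C)(C)C(C)=C | intermediate
6 | methyl (2R)-2-hydroxy-4-(hydroxymethyl)-3,3-dimethyl-2-(2-methylpropanoyl)pent-4-enoate | CC(C)C(=O)[C@@](O)(C(=O)OC)C(C)(C)C(=C)CO | intermediate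
7 | methyl (2R)-4-{[(tert-butyldimethylsilyl)oxy]methyl}-2-hydroxy-3,3-dimethyl-2-(2-methylpropanoyl)pent-4-enoate | CC(C)C(=O)[C@@](O)(C(=O)OC)C(C)(C)C(=C)CO[Si](C)(C)C(C)(C)C | intermediate
8 | 5-methylhex-4-enoic acid | CC(C)=CCCC(O)=O | starting material
9 | 5-methylhex-4-enoyl chloride | CC(C)=CCCC(Cl)=O | intermediate
10 | lithium alkoxide of 7 (not isolated) | CC(C)C(=O)[C@@]([O-])(C(=O)OC)C(C)(C)C(=C)CO[Si](C)(C)C(C)(C)C.[Li+] | intermediate
11 | methyl (2R)-4-{[(tert-butyldimethylsilyl)oxy]methyl}-3,3-dimethyl-2-[(5-methylhex-4-enoyl)oxy]-2-(2-methylpropanoyl)pent-4-enoate | CC(C)C(=O)[C@@](OC(=O)CCC=C(C)C)(C(=O)OC)C(C)(C)C(=C)CO[Si](C)(C)C(C)(C)C | intermediate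
12 | (5S)-5-(3-{[(tert-butyldimethylsilyl)oxy]methyl}-2-methylbut-3-en-2-yl)-4-hydroxy-3-(3-methylbut-2-en-1-yl)-5-(2-methylpropanoyl)furan-2(5H)-one | CC(C)=CCC1=C(O)[C@](C(=O)C(C)C)(C(C)(C)C(=C)CO[Si](C)(C)C(C)(C)C)OC1=O | intermediate
13 | (5S)-4-hydroxy-5-[3-(hydroxymethyl)-2-methylbut-3-en-2-yl]-3-(3-methylbut-2-en-1-yl)-5-(2-methylpropanoyl)furan-2(5H)-one | CC(C)=CCC1=C(O)[C@](C(=O)C(C)C)(C(C)(C)C(=C)CO)OC1=O | intermediate
14 | (5S)-5-(3-formyl-2-methylbut-3-en-2-yl)-4-hydroxy-3-(3-methylbut-2-en-1-yl)-5-(2-methylpropanoyl)furan-2(5H)-one | CC(C)=CCC1=C(O)[C@](C(=O)C(C)C)(C(C)(C)C(=C)C=O)OC1=O | intermediate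
15 | (1R,3R,5R)-4,4-dimethyl-1-(3-methylbut-2-en-1-yl)-5-(2-methylpropanoyl)-7,8-dioxo-6-oxabicyclo[3.2.1]octane-3-carbaldehyde | O=C[C@@H]1C[C@@]2(CC=C(C)C)C(=O)O[C@](C(=O)C(C)C)(C2=O)C1(C)C | intermediate
16 | (1R,3S,5R)-3-(2-methoxyethenyl)-4,4-dimethyl-1-(3-methylbut-2-en-1-yl)-5-(2-methylpropanoyl)-6-oxabicyclo[3.2.1]octane-7,8-dione (E/Z mixture) | COC=C[C@@H]1C[C@@]2(CC=C(C)C)C(=O)O[C@](C(=O)C(C)C)(C2=O)C1(C)C | intermediate
17 | [(1R,3S,5R)-4,4-dimethyl-1-(3-methylbut-2-en-1-yl)-5-(2-methylpropanoyl)-7,8-dioxo-6-oxabicyclo[3.2.1]octan-3-yl]acetaldehyde | O=CC[C@@H]1C[C@@]2(CC=C(C)C)C(=O)O[C@](C(=O)C(C)C)(C2=O)C1(C)C | intermediate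
18 | (1R,3R,5R)-4,4-dimethyl-1,3-bis(3-methylbut-2-en-1-yl)-5-(2-methylpropanoyl)-6-oxabicyclo[3.2.1]octane-7,8-dione | CC(C)=CC[C@@H]1C[C@@]2(CC=C(C)C)C(=O)O[C@](C(=O)C(C)C)(C2=O)C1(C)C | target

## Step count and risks

Total: 14 steps. Longest linear sequence: 13 steps (steps 1 to 5 and 7 to 14); step 6 is the only side branch.

**Step 11 (key step).** The ambident tetronate may close through oxygen to a fused dihydropyran, the C–C bond may reopen by retro-Michael reaction under the amine, or C6 may equilibrate incompletely. The cause is that the nucleophile is a highly stabilised anion and the C-adduct creates a quaternary centre between two carbonyl groups. Fallback, setting out from 13: zerovalent palladium (Pd(PPh3)4, toluene, 80 °C) would ionise the allylic alcohol, which the acidic tetronic acid activates. The tetronate carbon C1 would then close the same C1–C7 bond by intramolecular Tsuji–Trost alkylation to give (1R,5R)-4,4-dimethyl-3-methylidene-1-(3-methylbut-2-en-1-yl)-5-(2-methylpropanoyl)-6-oxabicyclo[3.2.1]octane-7,8-dione F1; O-allylation is reversible under palladium, so the C-allylated product should collect. Hydroboration of the exocyclic alkene with 9-BBN and oxidation with NaBO3 would give the hydroxymethyl compound (C6 epimers) F2. Dess–Martin oxidation and equilibration with catalytic pyrrolidine would return the route at 15.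

**Step 3.** The ene reaction may not proceed, because a tetrasubstituted alkene must bond to a carbonyl carbon flanked by two acyl groups inside the chiral pocket. Facial selectivity may also be poor, because the bulky alkene can override the shielding by the ligand. Fallback, setting out from 2: dimethyl isopropylidenemalonate would be reduced with iBu2AlH to 2-(propan-2-ylidene)propane-1,3-diol F3 and monosilylated (NaH, TBSCl) to 2-{[(tert-butyldimethylsilyl)oxy]methyl}-3-methylbut-2-en-1-ol F4. Rh2(OAc)4-catalysed O–H insertion of the carbenoid from 2 into F4 would give the allyloxy keto ester F5. A [2,3]-Wittig shift of its copper-chelated enolate (Cu(OTf)2, tBu-box enantiomer as required for (R)-7, Et3N) would form C4–C5 and return the route at 7, so that steps 3 to 5 fall away. If enantiocontrol in the shift is insufficient, the material would be resolved at 12 as a salt with a chiral amine.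

**Step 4.** The selenium ene step may be slow at the hindered 1,1-disubstituted alkene. Over-oxidation to the enal may follow, with closure onto the C4 hydroxyl as a lactol, or the new primary alcohol may lactonise onto the methyl ester. Fallback, setting out from 5: ene-type allylic chlorination with hypochlorous acid (Ca(OCl)2, solid CO2, CH2Cl2/water) would give methyl (2R)-4-(chloromethyl)-2-hydroxy-3,3-dimethyl-2-(2-methylpropanoyl)pent-4-enoate F6. Displacement with sodium formate (Bu4NI, DMF) would give the formate ester F7, and mild methanolysis (NaHCO3, MeOH) would return the route at 6.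

**Step 7.** Acylation may fail because the alkoxide is shielded between a quaternary carbon and two carbonyl groups. The alkoxide may also dehydrohalogenate 9 or fragment by retro-allylation. Fallback, setting out from 7: the smallest acyl group is installed instead (Ac2O, DMAP, pyridine, 50 °C) to give the acetate F8. Dieckmann closure (LiN(SiMe3)2, THF) would give the 3-unsubstituted tetronic acid F9. Palladium-catalysed C-allylation with methyl 3-methylbut-2-en-1-yl carbonate (Pd(PPh3)4, THF), in which the soft tetronate attacks the unsubstituted terminus of the π-allyl complex, would return the route at 12.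

**Step 12.** The basic ylide may deprotonate 15 at C6, after which the ring can open by retro-Michael elimination of the tetronate, or the ylide may add to the electron-poor C8 ketone. Fallback, setting out from 15: NaBH(OAc)3 would reduce only the aldehyde to the hydroxymethyl compound F10. Iodination (I2, PPh3, imidazole) would give the iodide F11, and zinc insertion (Zn dust, LiCl, THF) the alkylzinc iodide F12. Negishi coupling with 1-bromo-2-methylprop-1-ene (Pd(OAc)2, SPhos) would return the route at 18 without any strongly basic reagent and with C6 fixed at the aldehyde stage.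

## Further compounds

F1 | step 11 | (1R,5R)-4,4-dimethyl-3-methylidene-1-(3-methylbut-2-en-1-yl)-5-(2-methylpropanoyl)-6-oxabicyclo[3.2.1]octane-7,8-dione | C=C1C[C@@]2(CC=C(C)C)C(=O)O[C@](C(=O)C(C)C)(C2=O)C1(C)C
F2 | step 11 | (1R,5R)-3-(hydroxymethyl)-4,4-dimethyl-1-(3-methylbut-2-en-1-yl)-5-(2-methylpropanoyl)-6-oxabicyclo[3.2.1]octane-7,8-dione (C3 epimers) | OCC1C[C@@]2(CC=C(C)C)C(=O)O[C@](C(=O)C(C)C)(C2=O)C1(C)C
F3 | step 3 | 2-(propan-2-ylidene)propane-1,3-diol | CC(C)=C(CO)CO
F4 | step 3 | 2-{[(tert-butyldimethylsilyl)oxy]methyl}-3-methylbut-2-en-1-ol | CC(C)=C(CO)CO[Si](C)(C)C(C)(C)C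
F5 | step 3 | methyl 2-[(2-{[(tert-butyldimethylsilyl)oxy]methyl}-3-methylbut-2-en-1-yl)oxy]-4-methyl-3-oxopentanoate | CC(C)C(=O)C(OCC(CO[Si](C)(C)C(C)(C)C)=C(C)C)C(=O)OC
F6 | step 4 | methyl (2R)-4-(chloromethyl)-2-hydroxy-3,3-dimethyl-2-(2-methylpropanoyl)pent-4-enoate | CC(C)C(=O)[C@@](O)(C(=O)OC)C(C)(C)C(=C)CCl
F7 | step 4 | methyl (2R)-4-[(formyloxy)methyl]-2-hydroxy-3,3-dimethyl-2-(2-methylpropanoyl)pent-4-enoate | CC(C)C(=O)[C@@](O)(C(=O)OC)C(C)(C)C(=C)COC=O
F8 | step 7 | methyl (2R)-2-(acetyloxy)-4-{[(tert-butyldimethylsilyl)oxy]methyl}-3,3-dimethyl-2-(2-methylpropanoyl)pent-4-enoate | CC(C)C(=O)[C@@](OC(C)=O)(C(=O)OC)C(C)(C)C(=C)CO[Si](C)(C)C(C)(C)C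
F9 | step 7 | (5S)-5-(3-{[(tert-butyldimethylsilyl)oxy]methyl}-2-methylbut-3-en-2-yl)-4-hydroxy-5-(2-methylpropanoyl)furan-2(5H)-one | O=C1C=C(O)[C@](C(=O)C(C)C)(C(C)(C)C(=C)CO[Si](C)(C)C(C)(C)C)O1
F10 | step 12 | (1R,3R,5R)-3-(hydroxymethyl)-4,4-dimethyl-1-(3-methylbut-2-en-1-yl)-5-(2-methylpropanoyl)-6-oxabicyclo[3.2.1]octane-7,8-dione | OC[C@@H]1C[C@@]2(CC=C(C)C)C(=O)O[C@](C(=O)C(C)C)(C2=O)C1(C)C
F11 | step 12 | (1R,3R,5R)-3-(iodomethyl)-4,4-dimethyl-1-(3-methylbut-2-en-1-yl)-5-(2-methylpropanoyl)-6-oxabicyclo[3.2.1]octane-7,8-dione | IC[C@@H]1C[C@@]2(CC=C(C)C)C(=O)O[C@](C(=O)C(C)C)(C2=O)C1(C)C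
F12 | step 12 | iodo{[(1R,3R,5R)-4,4-dimethyl-1-(3-methylbut-2-en-1-yl)-5-(2-methylpropanoyl)-7,8-dioxo-6-oxabicyclo[3.2.1]octan-3-yl]methyl}zinc | I[Zn]C[C@@H]1C[C@@]2(CC=C(C)C)C(=O)O[C@](C(=O)C(C)C)(C2=O)C1(C)C
A1 | alternative 1 | methyl 2-formyl-5,5,8-trimethyl-2,4-bis(3-methylbut-2-en-1-yl)-6,7-dioxononanoate | CC(C)=CC[C@H](C[C@@](CC=C(C)C)(C(=O)OC)C=O)C(C)(C)C(=O)C(=O)C(C)C
A2 | alternative 1 | methyl 3-hydroxy-4,4-dimethyl-1,5-bis(3-methylbut-2-en-1-yl)-3-(2-methylpropanoyl)-2-oxocyclohexane-1-carboxylate | CC(C)=CC[C@@H]1C[C@@](CC=C(C)C)(C(=O)OC)C(=O)[C@](O)(C(=O)C(C)C)C1(C)C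
A3 | alternative 2 | 4-hydroxy-5-(2-methylpropanoyl)-3-(prop-2-en-1-yl)-3-[2-(prop-1-en-2-yl)pent-4-en-1-yl]furan-2(3H)-one | C=CC[C@H](C[C@@]1(CC=C)C(=O)OC(C(=O)C(C)C)=C1O)C(C)=C
A4 | alternative 2 | 4,4-dimethyl-5-(2-methylpropanoyl)-1,3-di(prop-2-en-1-yl)-6-oxabicyclo[3.2.1]octane-7,8-dione | C=CC[C@@H]1C[C@@]2(CC=C)C(=O)O[C@](C(=O)C(C)C)(C2=O)C1(C)C
A5 | alternative 3 | 5-(2-methylpropanoyl)-3,3-bis[(2E)-4-oxobut-2-en-1-yl]-5-(prop-1-en-2-yl)furan-2,4(3H,5H)-dione | O=C/C=C/CC1(C/C=C/C=O)C(=O)O[C@@](C(=O)C(C)C)(C(C)=C)C1=O
A6 | alternative 3 | (2E)-4-[4,4-dimethyl-5-(2-methylpropanoyl)-7,8-dioxo-3-(2-oxoethyl)-6-oxabicyclo[3.2.1]octan-1-yl]but-2-enal | O=CC[C@@H]1C[C@@]2(C/C=C/C=O)C(=O)O[C@](C(=O)C(C)C)(C2=O)C1(C)C
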